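**Slow start.** The south-west run crept: L read 12.8% of the D charged after 5.00 min. The north-west run, at 85 °C, began faster but seemed to bend: its first pace pointed to 14.7% by 30.0 s, and it read 9.0%. With a scatter of 1 percentage point, that was a hint.

| flask | D | E | Q | temperature | remark | time |
|---|---|---|---|---|---|---|
| south-west | 0.50 mM | 1.2 mM | 1 mM | 35 °C | run made earlier |  |
| north-west | 0.50 mM | 1.9 mM | 1 mM | 85 °C | run made earlier |  |
| gamma | 0.50 mM | 2.50 mM | 1.00 mM | 40 °C |  | 4.0 min |
| zeta | 0.50 mM | 2.50 mM | 1.00 mM | 100 °C |  | 4.0 min |
| eta | 0.50 mM | 2.50 mM | 1.00 mM | 70 °C |  | 4.0 min |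
| delta | 0.50 mM | 2.50 mM | 1.00 mM | 130 °C |  | 4.0 min |

- south-west (time / min: L / %, D / %): 0.417: 2.0, 99.1; 0.833: 4.8, 99.6; 2.00: 4.3, 93.6; 5.00: 12.8, 86.2
- north-west (time / s: L / %, D / %): 10.0: 4.9, 95.7; 12.0: 4.5, 94.1; 30.0: 9.0, 90.5

(standard deviation of a reading: 1 percentage point)

- the flask with the highest amount of L, in percent of the D charged ("all alike" if they lie within 1.5 percentage points) (gamma / zeta / eta / delta / all alike)
- final L, as a percentage of the D charged, in gamma
- final L, as a percentage of the D charged, in zeta
- final L, as a percentage of the D charged, in eta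
- final L, as a percentage of the D charged, in delta

- solid, in amounts per volume of the solution: Q
- at the start none of Q is in solution

**The reach.** I folded pace and bend into one number. At the south-west pace, the reach came to 1.14. The reach is the share of L that a pace lays down in the asked time, divided by the share at which the north-west run bent. I read it so: below one, pace rules; above one, a ceiling rules (kinetic against thermodynamic control). That bend was read at 85 °C, so this figure said little yet about the ceiling in a colder flask.

**One number?** It was not enough. The first north-west pace gave a reach of 13.1, larger, so the hot flasks lay far past the crossing, and there the ceiling's height mattered. South-west's last L stood above the north-west bend, so I took the ceiling to fall with heat. I reckoned about 10.2% in gamma, more in eta, and less again in zeta and delta.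

**The forecast.** It gave 23% for gamma, 44% for eta, 62% for zeta and 72% for delta, and it named delta: “Delta is still the likeliest highest”. My order differed: I put eta highest.

**The flasks.** L came to 13.1% in gamma, 18.9% in eta, 5.80% in zeta and 2.00% in delta, so the highest was eta.

    E + Z ⇌ G (K = 620 /M, k = 8.90 /M/s, Ea = 50.0 kJ/mol, ΔH = −21.0 kJ/mol)
    Q ⇌ Z, rate k2*(cs2 - [Z]) while solid is left; crystals form when [Z] > cs2 (solubility = 0.450 mM, k = 0.250 /s)
    D + Z ⇌ L (K = 140 /M, k = 51.0 /M/s, Ea = 58.0 kJ/mol, ΔH = −47.0 kJ/mol)
    (constants at 100 °C)

**Coming to rest.** Ten times the asked time lifts the reach to 11.4, yet L followed no pace in either flask. Eta had not come to rest: its solid Q went from 5.01% of its charge to 0%, and L fell from 18.9% to 13.7%. Delta had stopped by 2.00 min, with L at 2.00%, and at 40.0 min its L still stood at 2.00%.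

The data were generated by integration for an exercise; scatter was added.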